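**Retrosynthetic overview**

- The target, 2,5,6-tribromo-1-methyl-1H-indole-3-carbaldehyde, is traced back to 5,6-dibromo-1-methylindolin-2-one (9); one bromo-Vilsmeier operation installs C2–Br and C3–CHO and aromatises the five-membered ring.
- Structural feature: C3a of the benzo ring is ortho to N1 and para to the C6 bromine, and C2 sits at the lactam oxidation level. The five-membered ring can therefore be closed at the C3–C3a bond by a carbenoid at C3 tethered through the N1–C2 amide.
- Key disconnection: C3–C3a, by rhodium-carbenoid aromatic C–H substitution of 2-diazo-N-(3,4-dibromophenyl)-N-methylacetamide (8).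
- Diazoacetamide 8 is reached from 3,4-dibromoaniline (1) by mono-N-methylation, bromoacetylation and diazo formation with N,N'-ditosylhydrazine.
- Ring order: the benzene ring is bought with both bromines in place; the lactam ring is formed in step 4 and becomes the pyrrole ring in step 5.

Key step: step 4

Assumption: the target has no stereocentre and is taken as drawn; the N-methyl group is introduced before ring closure so that the anilide adopts the rotamer needed for cyclisation.

**Route**

Step 1
Reactants: 1 3,4-dibromoaniline
Product: 3 3,4-dibromo-N-methylaniline, via N-methoxymethyl aniline 2 (not isolated)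
Conditions: (CH2O)n (1.5 equiv), NaOMe (5 equiv), MeOH, rt; then NaBH4 (1.5 equiv), reflux
Reagents that add atoms: paraformaldehyde (formaldehyde unit), C=O
Why: Selective mono-N-methylation by reductive amination, in which methoxide-mediated condensation with formaldehyde stops at the N-(methoxymethyl)aniline 2 and NaBH4 then reduces the derived N-methylene imine, the aryl bromides being inert to borohydride.

Step 2
Reactants: 3 3,4-dibromo-N-methylaniline; 4 bromoacetyl bromide
Product: 5 2-bromo-N-(3,4-dibromophenyl)-N-methylacetamide
Conditions: BrCH2COBr (1.2 equiv), K2CO3, CH2Cl2, 0 °C to rt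
Reagents that add atoms: bromoacetyl bromide 4, BrCC(=O)Br
Why: N-acylation of a secondary aniline (Schotten–Baumann type), in which the acyl bromide is far more electrophilic than the alkyl bromide, so the nitrogen is acylated chemoselectively while the heterogeneous carbonate only scavenges HBr.

Step 3
Reactants: 5 2-bromo-N-(3,4-dibromophenyl)-N-methylacetamide; 6 N,N'-ditosylhydrazine
Product: 8 2-diazo-N-(3,4-dibromophenyl)-N-methylacetamide, via alkylated ditosylhydrazine 7 (not isolated)
Conditions: TsNHNHTs (2 equiv), DBU (5 equiv), THF, 0 °C to rt
Reagents that add atoms: N,N'-ditosylhydrazine 6, Cc1ccc(cc1)S(=O)(=O)NNS(=O)(=O)c1ccc(C)cc1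
Why: Diazo formation by the N,N'-ditosylhydrazine method, in which the sulfonyl hydrazide anion displaces the activated alpha-bromide (SN2) to give 7 and DBU then expels two p-toluenesulfinate ions in succession to unveil the diazo group under mild, non-acidic conditions that the diazoacetamide tolerates.

Step 4
Reactants: 8 2-diazo-N-(3,4-dibromophenyl)-N-methylacetamide
Product: 9 5,6-dibromo-1-methylindolin-2-one
Conditions: Rh2(O2CC3F7)4 (1 mol %), anhydrous CH2Cl2, rt, slow addition of 8
Reagents that add atoms: none
Why: The dirhodium tetracarboxylate (divalent rhodium) expels N2 from 8 to give an electrophilic rhodium carbenoid at the future C3, which is held over the ortho carbon because N-alkyl anilides prefer the rotamer with the aryl group on the side of the acyl carbon. Attack of the arene on the carbenoid gives a Wheland-type cyclohexadienyl cation and a hydrogen shift with release of the catalyst restores the benzene ring; this is the known dirhodium carboxylate-catalysed aromatic substitution of N-aryl diazoacetamides to 2-indolinones. The five-membered lactam ring (N1, C2, C3, C3a, C7a) closes at the C3–C3a bond, in a 5-exo-trig sense with respect to the arene C3a–C4 pi bond. No stereocentre is created. The step needs regioselection between the two ortho carbons: the required one is unhindered and lies para to the bromine that becomes C6–Br, whereas the other is wedged between nitrogen and bromine, so sterics should direct closure to the 5,6-dibromo isomer. The perfluorobutyrate ligands raise the electrophilicity of the carbenoid to offset the deactivated ring and favour aromatic substitution over insertion into the primary N-methyl C–H bonds (which would require a beta-lactam), while slow addition suppresses carbene dimerisation; ring expansion by cycloaddition is not expected here because it would need a fused four-membered ring.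

Step 5
Reactants: 9 5,6-dibromo-1-methylindolin-2-one
Product: 12 2,5,6-tribromo-1-methyl-1H-indole-3-carbaldehyde, via aminomethylene oxindole 10 (not isolated), via iminium bromide 11 (not isolated)
Conditions: POBr3 (2.5 equiv), DMF (3 equiv), ClCH2CH2Cl, 0 °C to 80 °C; then ice-water, rt
Reagents that add atoms: N,N-dimethylformamide, CN(C)C=O; phosphorus oxybromide, BrP(Br)(Br)=O; water, O
Why: Vilsmeier–Haack haloformylation of an oxindole, in which the bromoiminium reagent formylates the enolisable C3 to the aminomethylene lactam 10, activation of the lactam oxygen and bromide addition–elimination at C2 aromatise the ring to the iminium salt 11, and water hydrolyses this to the aldehyde without touching the N-methyl group or the aryl bromides.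

**Compound list**

1 | 3,4-dibromoaniline | Nc1ccc(Br)c(Br)c1 | starting material
2 | 3,4-dibromo-N-(methoxymethyl)aniline | COCNc1ccc(Br)c(Br)c1 | intermediate
3 | 3,4-dibromo-N-methylaniline | CNc1ccc(Br)c(Br)c1 | intermediate
4 | bromoacetyl bromide | BrCC(=O)Br | starting material
5 | 2-bromo-N-(3,4-dibromophenyl)-N-methylacetamide | BrCC(=O)N(C)c1ccc(Br)c(Br)c1 | intermediate
6 | N,N'-ditosylhydrazine | Cc1ccc(cc1)S(=O)(=O)NNS(=O)(=O)c1ccc(C)cc1 | starting material
7 | 2-[1,2-bis(4-methylphenylsulfonyl)hydrazinyl]-N-(3,4-dibromophenyl)-N-methylacetamide | Cc1ccc(cc1)S(=O)(=O)NN(CC(=O)N(C)c1ccc(Br)c(Br)c1)S(=O)(=O)c1ccc(C)cc1 | intermediate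
8 | 2-diazo-N-(3,4-dibromophenyl)-N-methylacetamide | [N-]=[N+]=CC(=O)N(C)c1ccc(Br)c(Br)c1 | intermediate
9 | 5,6-dibromo-1-methylindolin-2-one | CN1C(=O)Cc2cc(Br)c(Br)cc21 | intermediate
10 | (E)-5,6-dibromo-3-[(dimethylamino)methylidene]-1-methylindolin-2-one | CN(C)/C=C1/C(=O)N(C)c2cc(Br)c(Br)cc21 | intermediate
11 | dimethyl[(2,5,6-tribromo-1-methyl-1H-indol-3-yl)methylidene]ammonium bromide | C[N+](C)=Cc1c(Br)n(C)c2cc(Br)c(Br)cc12.[Br-] | intermediate
12 | 2,5,6-tribromo-1-methyl-1H-indole-3-carbaldehyde | Cn1c(Br)c(C=O)c2cc(Br)c(Br)cc21 | target

**Summary**

Total step count: 5. Longest linear sequence: 5 steps (1 → 3 → 5 → 8 → 9 → 12).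

Steps most likely to fail:

1. Step 4 (carbenoid ring closure). Attack on the doubly brominated, deactivated ring may be slow enough that bimolecular consumption of the carbenoid (dimerisation, O–H insertion with adventitious water) takes over, or regiocontrol between the two ortho positions may be incomplete. The fallback forms the same C3–C3a bond by a radical instead of a carbenoid; it sets out from bromoacetamide 5 and comes back at oxindole 9. Displacement of the bromide with KSC(S)OEt in acetone at rt should give O-ethyl S-[2-[(3,4-dibromophenyl)(methyl)amino]-2-oxoethyl] dithiocarbonate F1. Portionwise addition of stoichiometric dilauroyl peroxide in refluxing 1,2-dichloroethane should then generate the carbamoylmethyl radical, which adds to the free ortho carbon. The peroxide oxidises the resulting cyclohexadienyl radical, and loss of a proton gives 9. Radical addition is far less sensitive to the electron-poor ring than the electrophilic carbenoid.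

2. Step 3 (diazo formation). Alkylation of the ditosylhydrazide by the bromoacetamide may be sluggish, DBU may be quaternised by the bromide, or the sequence may stall after loss of only one sulfinate. The fallback builds the diazo group by diazo transfer and deacylation; it sets out from N-methylaniline 3 and comes back at diazoacetamide 8. Acetoacetylation with 2,2,6-trimethyl-4H-1,3-dioxin-4-one in xylene at 130 °C (acetylketene trapping) should give N-(3,4-dibromophenyl)-N-methyl-3-oxobutanamide F2. Regitz diazo transfer with 4-acetamidobenzenesulfonyl azide and Et3N in MeCN should give 2-diazo-N-(3,4-dibromophenyl)-N-methyl-3-oxobutanamide F3. Deacetylation with aqueous KOH in MeCN at rt then gives 8.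

3. Step 5 (bromoformylation). The sequence may stall at the aminomethylene lactam stage, with incomplete conversion of the lactam carbonyl into C2–Br, or the C2 bromine may be lost hydrolytically during the aqueous quench. The fallback separates the two events; it sets out from oxindole 9 and comes back at target 12. POBr3 with imidazole in refluxing 1,2-dichloroethane should convert the lactam into 2,5,6-tribromo-1-methyl-1H-indole F4. Rieche formylation (Cl2CHOMe, TiCl4, CH2Cl2, −78 to 0 °C, aqueous work-up) at the nucleophilic C3 then gives 12.

**Further compounds**

F1 | step 4 | O-ethyl S-[2-[(3,4-dibromophenyl)(methyl)amino]-2-oxoethyl] dithiocarbonate | CCOC(=S)SCC(=O)N(C)c1ccc(Br)c(Br)c1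
F2 | step 3 | N-(3,4-dibromophenyl)-N-methyl-3-oxobutanamide | CC(=O)CC(=O)N(C)c1ccc(Br)c(Br)c1
F3 | step 3 | 2-diazo-N-(3,4-dibromophenyl)-N-methyl-3-oxobutanamide | CC(=O)C(=[N+]=[N-])C(=O)N(C)c1ccc(Br)c(Br)c1
F4 | step 5 | 2,5,6-tribromo-1-methyl-1H-indole | Cn1c(Br)cc2cc(Br)c(Br)cc21
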